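The bench next door keeps a dilute neighbour of the east flask at 0.0030 M of starting material, and the reckoning below will carry over to it.

    starting material ⇌ ring (K1 = 1.6, k1 = 0.050 s⁻¹)
    2 starting material → open dimer (k2 = 2.1 L mol⁻¹ s⁻¹)

| setting | north-east | south | east |
|---|---|---|---|
| starting material | 0.012 M | 0.012 M | 0.012 M |
| time | 12 min | 15 min | 10 min |

* which of these there is most of at the end, counted by the starting material in it, north-east (open dimer / starting material / ring)
* which of these there is most of at the end, counted by the starting material in it, south (open dimer / starting material / ring)
* which of these there is most of at the end, counted by the starting material in it, east (open dimer / starting material / ring)
* final amount of the leader among these, as a percentage of the starting material charged, in north-east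
* final amount of the leader among these, as a percentage of the starting material charged, in south
* final amount of the leader among these, as a percentage of the starting material charged, in east

You take over a pool, starting material plus ring, with ring as its resting state. The two trade places with a relaxation half-life of 0.142 min, far shorter than the clock below, so freeze their ratio at 1.6 of ring to one of starting material. That leaves 38.5% of the pool free to dimerise, and the pool falls as a second-order charge.

Here that gives 2.24 min. Call it the pool clock: the time in which the pool falls to half its charge, the square of one plus K1 over twice k2 times the charge. Whatever has left the pool is open dimer, so open dimer holds the time over the time plus the clock.

When you come back, I expect open dimer to lead, at 84.3% in north-east, 87.0% in south and 81.7% in east, each more than what stays in its pool. Don't thin the charge: the clock runs as one over it.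

The forecast says open dimer at 84.1% in north-east, open dimer at 86.8% in south and open dimer at 81.6% in east, on the ground that “The ring equilibrium relaxes fast”. In north-east my figure and the forecast's differ by 0.2 percentage points.

The flasks give open dimer at 84.1% in north-east, open dimer at 86.8% in south and open dimer at 81.6% in east. North-east already held 73.4% open dimer at 6.00 min, where the clock gives 72.8%. The neighbour holds a quarter of the charge, so its clock is 8.94 min, which gives 52.8% open dimer at 10.0 min. That flask stood at 53.9%.

The numbers of this flask were chosen freely.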